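**Retrosynthetic overview**

1. The target comes from an all-cis cyclohexenol triene that already carries both angelates, by two late alkene epoxidations: C1–OH-directed on ring C3=C4, then reagent-controlled (Shi) on side-chain C10=C11.
2. The cyclohexenol comes from open-chain (3Z,6E)-2,8-bis(angeloyloxy)farnesa-3,6,10-trienal by a type I carbonyl-ene cyclisation forming C1–C6. This closes the cyclohexane C1–C6 (the only ring of the C15 skeleton), sets C1 and C6, turns the C14 methyl into the exocyclic methylene and frees the only hydroxyl.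
3. Enabling feature: the homoallylic alcohol array C1(OH)–C6–C7(=C14H2) across ring bond C1–C6, together with the (3Z)-alkene C3=C4 (the later oxirane) that holds C2 and C5 cis so C1 can reach C6.
4. The aldehyde comes from a triol (C1 silylation, double angeloylation at C2/C8, desilylation, oxidation), made by a Z-selective Wittig union (C3=C4) of an (R)-glycerate-derived methyl ketone with a C4–C12 phosphonium salt built from homoprenyl bromide (E-selective SeO2 oxidation, Brown allylation for C8, cross-metathesis for the prenyl end).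
5. Ring order: carbocycle C1–C6 from an acyclic chain in the key step; afterwards only the two oxiranes are added as alkene oxidations (C3–C4, then C10–C11).

Key step: step 14

Numbering used throughout (bisabolane/farnesane): C1 (ring CHOH; aldehyde carbon of the open-chain precursors), C2 (CH–OAng), C3 (C–CH3, methyl = C15), C4, C5 (CH2), C6, C7 (C14 = its methyl, later the exocyclic methylene), C8 (CH–OAng), C9, C10, C11 (methyls C12, C13). Ang = angeloyl = (Z)-2-methylbut-2-enoyl. In this numbering the target is (1R,2R,3S,4S,6S,8S,10R).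

Remark (assumption): the two oxiranes are treated as oxidation-level functional groups on the monocarbocyclic skeleton, so they are introduced by the last two oxidations. Oxone is written as its active salt KHSO5.

**Route**

Step 1
Reactants: 1 5-bromo-2-methylpent-2-ene
Product: 3 (E)-5-bromo-2-methylpent-2-enal, via allylic alcohol 2 (not isolated)
Conditions: SeO2 (1.2 equiv), 1,4-dioxane/H2O, 80 °C
Reagents that add atoms: selenium dioxide, O=[Se]=O
Why: SeO2 allylic oxidation (ene reaction then [2,3]-shift) attacks the more substituted alkene terminus and selects the methyl trans to the chain, so in-flask oxidation of the first-formed allylic alcohol should give the (E)-enal with the remaining methyl (C14) cis to C5; the primary bromide is inert.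

Step 2
Reactants: 3 (E)-5-bromo-2-methylpent-2-enal
Product: 5 (4S,5E)-8-bromo-5-methylocta-1,5-dien-4-ol, via borinate ester 4 (not isolated)
Conditions: (−)-Ipc2B(allyl) (from (+)-α-pinene), Et2O, −78 °C; then NaOH, H2O2, 0 °C to rt
Reagents that add atoms: (−)-B-allyldiisopinocampheylborane, C=CCB([C@@H]1C[C@@H]2C[C@H]([C@H]1C)C2(C)C)[C@@H]1C[C@@H]2C[C@H]([C@H]1C)C2(C)C
Why: Brown asymmetric allylboration through a closed chair transition state; the (+)-α-pinene-derived reagent should add to the Si face of the 2-methyl-2-enal (as with benzaldehyde-type aldehydes) and set C8 as S, and peroxide work-up releases the carbinol.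

Step 3
Reactants: 5 (4S,5E)-8-bromo-5-methylocta-1,5-dien-4-ol
Product: 6 (5S,6E)-9-bromo-2,6-dimethylnona-2,6-dien-5-ol
Conditions: Grubbs II (3 mol%), 2-methyl-2-butene (large excess), CH2Cl2, 40 °C
Reagents that add atoms: 2-methyl-2-butene, CC=C(C)C
Why: Olefin cross-metathesis with 2-methyl-2-butene is the standard allyl-to-prenyl conversion; the trisubstituted C6=C7 alkene does not engage the Ru carbene and C8 is untouched.

Step 4
Reactants: 6 (5S,6E)-9-bromo-2,6-dimethylnona-2,6-dien-5-ol
Product: 7 (5S,6E)-9-bromo-2,6-dimethyl-5-(triethylsilyloxy)nona-2,6-diene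
Conditions: TESCl, imidazole, CH2Cl2, 0 °C to rt
Reagents that add atoms: chlorotriethylsilane, CC[Si](Cl)(CC)CC
Why: Routine silylation; TES is chosen because it later falls together with the acetonide under mild aqueous acid.

Step 5
Reactants: 7 (5S,6E)-9-bromo-2,6-dimethyl-5-(triethylsilyloxy)nona-2,6-diene
Product: 8 [(3E,5S)-4,8-dimethyl-5-(triethylsilyloxy)nona-3,7-dien-1-yl]triphenylphosphonium bromide
Conditions: PPh3 (2 equiv), iPr2NEt (0.1 equiv), MeCN, 85 °C
Reagents that add atoms: triphenylphosphine, c1ccc(cc1)P(c1ccccc1)c1ccccc1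
Why: SN2 quaternisation of the primary homoallylic bromide; the trace amine base guards the TES ether against adventitious HBr.

Step 6
Reactants: 9 methyl (R)-2,2-dimethyl-1,3-dioxolane-4-carboxylate
Product: 10 (R)-N-methoxy-N,2,2-trimethyl-1,3-dioxolane-4-carboxamide
Conditions: MeNH(OMe)·HCl, iPrMgCl, THF, −20 to 0 °C
Reagents that add atoms: N,O-dimethylhydroxylamine hydrochloride, CNOC.Cl
Why: Weinreb amide formation from the ester with the chloromagnesium amide made in situ; the low temperature avoids epimerisation of the α-alkoxy stereocentre.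

Step 7
Reactants: 10 (R)-N-methoxy-N,2,2-trimethyl-1,3-dioxolane-4-carboxamide
Product: 12 (R)-1-(2,2-dimethyl-1,3-dioxolan-4-yl)ethan-1-one, via magnesium hemiaminal 11 (not isolated)
Conditions: MeMgBr, THF, −78 to 0 °C; then aq. NH4Cl
Reagents that add atoms: methylmagnesium bromide, C[Mg]Br
Why: Weinreb ketone synthesis; the chelated tetrahedral adduct resists over-addition and collapses to the methyl ketone only on quench.

Step 8
Reactants: 8 [(3E,5S)-4,8-dimethyl-5-(triethylsilyloxy)nona-3,7-dien-1-yl]triphenylphosphonium bromide; 12 (R)-1-(2,2-dimethyl-1,3-dioxolan-4-yl)ethan-1-one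
Product: 14 (4S)-2,2-dimethyl-4-[(2Z,5E,7S)-6,10-dimethyl-7-(triethylsilyloxy)undeca-2,5,9-trien-2-yl]-1,3-dioxolane, via phosphorus ylide 13 (not isolated)
Conditions: NaHMDS (1.0 equiv), THF, −78 °C; then 12, −78 °C to rt
Reagents that add atoms: none
Why: Wittig olefination of an α-alkoxy methyl ketone with a non-stabilised ylide, a reaction type known to place the oxygenated carbon cis to the ylide-derived chain, should give the (3Z)-alkene (C2 cis to C5); low temperature and the non-nucleophilic base keep C2 intact (its descriptor changes from R to S only through CIP priorities).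

Step 9
Reactants: 14 (4S)-2,2-dimethyl-4-[(2Z,5E,7S)-6,10-dimethyl-7-(triethylsilyloxy)undeca-2,5,9-trien-2-yl]-1,3-dioxolane
Product: 15 (2S,3Z,6E,8S)-3,7,11-trimethyldodeca-3,6,10-triene-1,2,8-triol
Conditions: AcOH/THF/H2O (3:1:1), 40 °C
Reagents that add atoms: none
Why: Mild acid hydrolysis cleaves the terminal acetonide and the TES ether in one operation without ionising the two allylic carbinols.

Step 10
Reactants: 15 (2S,3Z,6E,8S)-3,7,11-trimethyldodeca-3,6,10-triene-1,2,8-triol
Product: 16 (2S,3Z,6E,8S)-1-(tert-butyldimethylsilyloxy)-3,7,11-trimethyldodeca-3,6,10-triene-2,8-diol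
Conditions: TBSCl (1.05 equiv), imidazole, CH2Cl2, −20 to 0 °C
Reagents that add atoms: tert-butyldimethylsilyl chloride, CC(C)(C)[Si](C)(C)Cl
Why: Steric differentiation; the primary C1 hydroxyl silylates much faster than the two secondary allylic hydroxyls.

Step 11
Reactants: 16 (2S,3Z,6E,8S)-1-(tert-butyldimethylsilyloxy)-3,7,11-trimethyldodeca-3,6,10-triene-2,8-diol
Product: 17 (2S,3Z,6E,8S)-2,8-bis(angeloyloxy)-1-(tert-butyldimethylsilyloxy)-3,7,11-trimethyldodeca-3,6,10-triene
Conditions: angelic acid, 2,4,6-trichlorobenzoyl chloride, Et3N, toluene, rt; then 16, 75 °C (no DMAP)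
Reagents that add atoms: angelic acid, C/C=C(/C)C(=O)O
Why: Yamaguchi-type esterification through the angelic/2,4,6-trichlorobenzoic mixed anhydride without DMAP is the established way to acylate hindered secondary alcohols with angelic acid while suppressing Z-to-E isomerisation to the tiglate; both secondary hydroxyls are esterified in one operation.

Step 12
Reactants: 17 (2S,3Z,6E,8S)-2,8-bis(angeloyloxy)-1-(tert-butyldimethylsilyloxy)-3,7,11-trimethyldodeca-3,6,10-triene
Product: 18 (2S,3Z,6E,8S)-2,8-bis(angeloyloxy)-3,7,11-trimethyldodeca-3,6,10-trien-1-ol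
Conditions: HF·pyridine, pyridine, THF, 0 °C to rt
Reagents that add atoms: none
Why: Buffered, weakly acidic fluoride cleavage of the primary TBS ether, chosen to avoid base-induced 2-to-1 acyl migration.

Step 13
Reactants: 18 (2S,3Z,6E,8S)-2,8-bis(angeloyloxy)-3,7,11-trimethyldodeca-3,6,10-trien-1-ol
Product: 19 (2S,3Z,6E,8S)-2,8-bis(angeloyloxy)-3,7,11-trimethyldodeca-3,6,10-trienal
Conditions: Dess–Martin periodinane, NaHCO3, CH2Cl2, 0 °C; used at once
Reagents that add atoms: none
Why: Dess–Martin oxidation under bicarbonate buffering is non-basic and non-epimerising, as the α-acyloxy β,γ-unsaturated aldehyde requires.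

Step 14
Reactants: 19 (2S,3Z,6E,8S)-2,8-bis(angeloyloxy)-3,7,11-trimethyldodeca-3,6,10-trienal
Product: 21 (1R,2S,6S,8S)-2,8-bis(angeloyloxy)bisabola-3,7(14),10-trien-1-ol, via aluminium alkoxide 20 (not isolated)
Conditions: Me2AlCl (2.2 equiv), CH2Cl2 (0.01 M), −78 to −40 °C; then aq. Rochelle salt
Reagents that add atoms: none
Why: Me2AlCl binds the aldehyde and C1 is attacked by C6 of the (6E)-alkene while an allylic hydrogen of the C14 methyl passes to the carbonyl oxygen through a six-membered, concerted but asynchronous array (intramolecular type I carbonyl-ene reaction), after which the aluminium alkoxide loses methane so that no protic acid is set free. The closest known reaction is the Lewis-acid-mediated cyclisation of citronellal to the isopulegols, here applied to an α-acyloxy aldehyde. The cyclohexene closes by C1–C6 bond formation in a 6-exo-trig mode (carbonyl oxygen and C7 both exocyclic) through a half-chair in which the pre-set (3Z)-alkene spans C2–C5. C6 and the C1/C6 relationship are set by the pericyclic geometry: C7 sits equatorial, and because the only good hydrogen donor is the C14 methyl, which lies cis to the C5 tether in the (6E)-alkene, the carbonyl oxygen must sit axial on the C5 side to reach it, giving C1–OH cis to the C6 side chain (the O-equatorial array could only take the C8–H, which is geminal to an acyloxy group and would give an enol ester). The C1/C2 relationship and the absolute sense are set by C2: with C3 necessarily gauche to the forming bond as part of the ring, the C2–OAng bond lies pseudo-equatorial and antiperiplanar to the incoming C6 (polar Felkin–Anh arrangement, also compatible with aluminium bridging the two oxygens), so C1–O ends cis to C2–O and the all-cis C1/C2/C6 triad results. The step needs chemoselectivity (only C6 can reach C1 through a six-membered array, since C3=C4 is too close and C10=C11 would need a ten-membered ring) and ene rather than cationic Prins behaviour, which Me2AlCl as Lewis acid and proton scavenger at low temperature and the absence of any epoxide at this stage should secure.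

Step 15
Reactants: 21 (1R,2S,6S,8S)-2,8-bis(angeloyloxy)bisabola-3,7(14),10-trien-1-ol
Product: 22 (1R,2R,3S,4S,6S,8S)-2,8-bis(angeloyloxy)-3,4-epoxybisabola-7(14),10-dien-1-ol
Conditions: VO(acac)2 (5 mol%), t-BuOOH (1.5 equiv), CH2Cl2, 0 °C to rt
Reagents that add atoms: tert-butyl hydroperoxide, CC(C)(C)OO
Why: Vanadium-catalysed hydroxyl-directed epoxidation; the axial homoallylic C1–OH binds the vanadium peroxide and delivers oxygen to its own face of ring C3=C4 (cyclohex-3-en-1-ols are known to give cis-epoxy alcohols), setting C3 and C4, while the undirected C10=C11 alkene, the electron-poor angelates and the ester-deactivated 1,1-disubstituted C7=C14 should not react (C2 becomes R only through CIP priorities).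

Step 16
Reactants: 22 (1R,2R,3S,4S,6S,8S)-2,8-bis(angeloyloxy)-3,4-epoxybisabola-7(14),10-dien-1-ol
Product: 23 (1R,2R,3S,4S,6S,8S,10R)-2,8-bis(angeloyloxy)-3,4:10,11-diepoxybisabol-7(14)-en-1-ol
Conditions: D-fructose-derived Shi ketone (30 mol%), Oxone, K2CO3, Bu4NHSO4 (cat.), MeCN/DMM/aq. Na2B4O7 buffer (pH about 10.5), −5 °C
Reagents that add atoms: potassium peroxymonosulfate (Oxone), [K+].[O-]S(=O)(=O)OO
Why: Shi asymmetric epoxidation; the ketone-derived dioxirane epoxidises the only remaining electron-rich trisubstituted alkene through a spiro transition state and should set C10 as R under reagent control, leaving the ester-deactivated C7=C14 and the conjugated angelate alkenes untouched.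

**Compound list**

1 | 5-bromo-2-methylpent-2-ene | CC(C)=CCCBr | starting material
2 | (E)-5-bromo-2-methylpent-2-en-1-ol | C/C(CO)=C\CCBr | intermediate
3 | (E)-5-bromo-2-methylpent-2-enal | C/C(C=O)=C\CCBr | intermediate
4 | bis(isopinocampheyl)borinate ester of alcohol 5 | C/C([C@H](CC=C)OB([C@@H]1C[C@@H]2C[C@H]([C@H]1C)C2(C)C)[C@@H]1C[C@@H]2C[C@H]([C@H]1C)C2(C)C)=C\CCBr | intermediate
5 | (4S,5E)-8-bromo-5-methylocta-1,5-dien-4-ol | C/C([C@H](CC=C)O)=C\CCBr | intermediate
6 | (5S,6E)-9-bromo-2,6-dimethylnona-2,6-dien-5-ol | C/C([C@H](CC=C(C)C)O)=C\CCBr | intermediate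
7 | (5S,6E)-9-bromo-2,6-dimethyl-5-(triethylsilyloxy)nona-2,6-diene | C/C([C@H](CC=C(C)C)O[Si](CC)(CC)CC)=C\CCBr | intermediate
8 | [(3E,5S)-4,8-dimethyl-5-(triethylsilyloxy)nona-3,7-dien-1-yl]triphenylphosphonium bromide | C/C([C@H](CC=C(C)C)O[Si](CC)(CC)CC)=C\CC[P+](c1ccccc1)(c1ccccc1)c1ccccc1.[Br-] | intermediate
9 | methyl (R)-2,2-dimethyl-1,3-dioxolane-4-carboxylate | COC(=O)[C@@H]1OC(C)(C)OC1 | starting material
10 | (R)-N-methoxy-N,2,2-trimethyl-1,3-dioxolane-4-carboxamide | CON(C)C(=O)[C@@H]1OC(C)(C)OC1 | intermediate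
11 | bromomagnesium salt of the tetrahedral N,O-hemiaminal from 10 and MeMgBr | CON(C)C(C)(O[Mg]Br)[C@@H]1OC(C)(C)OC1 | intermediate
12 | (R)-1-(2,2-dimethyl-1,3-dioxolan-4-yl)ethan-1-one | CC(=O)[C@@H]1OC(C)(C)OC1 | intermediate
13 | [(3E,5S)-4,8-dimethyl-5-(triethylsilyloxy)nona-3,7-dien-1-ylidene]triphenylphosphorane | C/C([C@H](CC=C(C)C)O[Si](CC)(CC)CC)=C\CC=P(c1ccccc1)(c1ccccc1)c1ccccc1 | intermediate
14 | (4S)-2,2-dimethyl-4-[(2Z,5E,7S)-6,10-dimethyl-7-(triethylsilyloxy)undeca-2,5,9-trien-2-yl]-1,3-dioxolane | C/C([C@H](CC=C(C)C)O[Si](CC)(CC)CC)=C\C/C=C(/C)[C@@H]1OC(C)(C)OC1 | intermediate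
15 | (2S,3Z,6E,8S)-3,7,11-trimethyldodeca-3,6,10-triene-1,2,8-triol | C/C([C@H](CC=C(C)C)O)=C\C/C=C(/C)[C@H](O)CO | intermediate
16 | (2S,3Z,6E,8S)-1-(tert-butyldimethylsilyloxy)-3,7,11-trimethyldodeca-3,6,10-triene-2,8-diol | C/C([C@H](CC=C(C)C)O)=C\C/C=C(/C)[C@H](O)CO[Si](C)(C)C(C)(C)C | intermediate
17 | (2S,3Z,6E,8S)-2,8-bis(angeloyloxy)-1-(tert-butyldimethylsilyloxy)-3,7,11-trimethyldodeca-3,6,10-triene | C/C([C@H](CC=C(C)C)OC(=O)/C(C)=C\C)=C\C/C=C(/C)[C@H](OC(=O)/C(C)=C\C)CO[Si](C)(C)C(C)(C)C | intermediate
18 | (2S,3Z,6E,8S)-2,8-bis(angeloyloxy)-3,7,11-trimethyldodeca-3,6,10-trien-1-ol | C/C([C@H](CC=C(C)C)OC(=O)/C(C)=C\C)=C\C/C=C(/C)[C@H](OC(=O)/C(C)=C\C)CO | intermediate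
19 | (2S,3Z,6E,8S)-2,8-bis(angeloyloxy)-3,7,11-trimethyldodeca-3,6,10-trienal | C/C([C@H](CC=C(C)C)OC(=O)/C(C)=C\C)=C\C/C=C(/C)[C@H](OC(=O)/C(C)=C\C)C=O | intermediate
20 | chloro(methyl)aluminium alkoxide of 21 | C=C([C@H](CC=C(C)C)OC(=O)/C(C)=C\C)[C@@H]1CC=C(C)[C@H](OC(=O)/C(C)=C\C)[C@@H]1O[Al](C)Cl | intermediate
21 | (1R,2S,6S,8S)-2,8-bis(angeloyloxy)bisabola-3,7(14),10-trien-1-ol (ring 1-OH, 2-OAng and 6-side chain all cis) | C=C([C@H](CC=C(C)C)OC(=O)/C(C)=C\C)[C@@H]1CC=C(C)[C@H](OC(=O)/C(C)=C\C)[C@@H]1O | intermediate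
22 | (1R,2R,3S,4S,6S,8S)-2,8-bis(angeloyloxy)-3,4-epoxybisabola-7(14),10-dien-1-ol | C=C([C@H](CC=C(C)C)OC(=O)/C(C)=C\C)[C@@H]1C[C@@H]2O[C@]2(C)[C@H](OC(=O)/C(C)=C\C)[C@@H]1O | intermediate
23 | (1R,2R,3S,4S,6S,8S,10R)-2,8-bis(angeloyloxy)-3,4:10,11-diepoxybisabol-7(14)-en-1-ol (CNP0296086.3) | C=C([C@H](C[C@H]1OC1(C)C)OC(=O)/C(C)=C\C)[C@@H]1C[C@@H]2O[C@]2(C)[C@H](OC(=O)/C(C)=C\C)[C@@H]1O | target

**Step count and risks**

Total step count: 16. Longest linear sequence: 14 steps (steps 1–5 and 8–16, from 1).

Most likely to fail: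

1. Step 14. The cyclisation may leave the concerted ene course for a stepwise cationic (Prins-type) closure, which would erode control at C1 (O-equatorial closure) or divert the C7 cation, and the 1,2-induction from C2 may be incomplete. Fallback (sets out from 19, returns at 21): the C1 configuration is taken out of the pericyclic step. Aldehyde 19 is cyclised with whichever Lewis acid gives the cleanest C1–C6 closure (for example ZnBr2 in CH2Cl2), accepting the C1-epimeric alcohol (1S,2S,6S,8S)-2,8-bis(angeloyloxy)bisabola-3,7(14),10-trien-1-ol F1, alone or mixed with 21. Dess–Martin oxidation (NaHCO3, 0 °C) converges both epimers on the ring ketone (2S,6S,8S)-2,8-bis(angeloyloxy)bisabola-3,7(14),10-trien-1-one F2. L-Selectride (THF, −78 °C), which attacks a cyclohexanone flanked by two equatorial substituents from the equatorial direction, should then give, through the lithium alkoxide of 21 F3, the axial all-cis alcohol 21.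

2. Step 15. Oxygen may be delivered to the other homoallylic alkene (C7=C14), or the reaction may stall on the ester-deactivated, crowded cis face. Fallback (from 21, back at 22): the oxygen is delivered through a covalent tether instead of a metal alkoxide. Alcohol 21 is converted into its tert-butyl carbonate, the 1-O-Boc derivative of 21 F4 (Boc2O, DMAP cat., MeCN). Iodocarbonate cyclisation (NIS, MeCN, −20 °C; iodonium formation at the untethered C10=C11 alkene is reversible and finds no nucleophile) should give the cyclic 1,3-iodocarbonate F5 by 6-exo attack of the carbonate oxygen on C3 anti to iodine at C4. Brief K2CO3/MeOH at 0 °C cleaves the carbonate, and the C3 alkoxide displaces the C4 iodide to give 22 with the oxirane cis to C1–OH.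

3. Step 16. The pH 10.5 buffer may cause 2-to-1 angeloyl migration in the cis-hydroxy ester, or partial ester loss, during the epoxidation. Fallback (from 22, back at 23): the hydroxy ester is masked during the basic step. Alcohol 22 is silylated (TESOTf, 2,6-lutidine, CH2Cl2, −78 °C) to the 1-O-triethylsilyl ether of 22 F6, which has no free hydroxyl and is epoxidised under the same Shi conditions to the 1-O-triethylsilyl ether of 23 F7. HF·pyridine buffered with pyridine (THF, 0 °C), conditions that trisubstituted epoxides are known to survive, then returns 23.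

Further compounds
F1 | step 14 | (1S,2S,6S,8S)-2,8-bis(angeloyloxy)bisabola-3,7(14),10-trien-1-ol (C1 epimer of 21) | C=C([C@H](CC=C(C)C)OC(=O)/C(C)=C\C)[C@@H]1CC=C(C)[C@H](OC(=O)/C(C)=C\C)[C@H]1O
F2 | step 14 | (2S,6S,8S)-2,8-bis(angeloyloxy)bisabola-3,7(14),10-trien-1-one | C=C([C@H](CC=C(C)C)OC(=O)/C(C)=C\C)[C@@H]1CC=C(C)[C@H](OC(=O)/C(C)=C\C)C1=O
F3 | step 14 | lithium alkoxide of 21 | C=C([C@H](CC=C(C)C)OC(=O)/C(C)=C\C)[C@@H]1CC=C(C)[C@H](OC(=O)/C(C)=C\C)[C@@H]1O[Li]
F4 | step 15 | 1-O-(tert-butoxycarbonyl) derivative of 21 | C=C([C@H](CC=C(C)C)OC(=O)/C(C)=C\C)[C@@H]1CC=C(C)[C@H](OC(=O)/C(C)=C\C)[C@@H]1OC(=O)OC(C)(C)C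
F5 | step 15 | cyclic 1,3-carbonate (O1–C(=O)–O3) of the 4-iodo-1,3-diol, iodine trans to the carbonate oxygens | C=C([C@H](CC=C(C)C)OC(=O)/C(C)=C\C)[C@@H]1C[C@@H](I)[C@]2(C)OC(=O)O[C@H]1[C@H]2OC(=O)/C(C)=C\C
F6 | step 16 | 1-O-triethylsilyl ether of 22 | C=C([C@H](CC=C(C)C)OC(=O)/C(C)=C\C)[C@@H]1C[C@@H]2O[C@]2(C)[C@H](OC(=O)/C(C)=C\C)[C@@H]1O[Si](CC)(CC)CC
F7 | step 16 | 1-O-triethylsilyl ether of 23 | C=C([C@H](C[C@H]1OC1(C)C)OC(=O)/C(C)=C\C)[C@@H]1C[C@@H]2O[C@]2(C)[C@H](OC(=O)/C(C)=C\C)[C@@H]1O[Si](CC)(CC)CC
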